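**Retrosynthetic overview**

1. Both cinnamate esters are attached last by chemoselective Mitsunobu esterification of unprotected p-coumaric acid (at C3–CH2OH) and ferulic acid (at the C5 propanol, freed from its TBS ether in between).
2. The trans core alcohol comes from a cis C3 methyl ester by base epimerization at C3, ester reduction and hydrogenolysis of the ring C benzyl ether, all before any alkene is present.
3. Ring B (the dihydrofuran) is the only ring made; rings A (benzo ring) and C (guaiacyl ring) are bought. It closes by forming C2–C3 through an enantioselective dirhodium-carbene 1,5 C–H insertion of an aryldiazoacetate on ring A into the OCH2 of its ortho 4-benzyloxy-3-methoxybenzyl ether, setting C2 and C3 together.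
4. Enabling feature: C2–H lies between O1 and the electron-rich ring C and sits five atoms from C3, while C3 carries a CH2O carbon that can be held as CO2Me, so ring A (donor) and the ester (acceptor) stabilize a carbene exactly at C3.
5. The diazo ester comes from dihydroconiferyl alcohol by O-allylation and Claisen rearrangement (ortho two-carbon unit), Mitsunobu benzylation with O-benzylvanillyl alcohol, oxidative cleavage of the allyl group to the arylacetate, and diazo transfer.

Key step: step 9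

Assumption: Rh2(S-PTTL)4 is taken to deliver the (2R) configuration at the new O-bearing carbon in step 9; should the sense prove opposite, Rh2(R-PTTL)4 is used and nothing else changes.

**Route**

Step 1
Reactants: 1 4-(3-hydroxypropyl)-2-methoxyphenol (dihydroconiferyl alcohol)
Product: 2 3-[3-methoxy-4-(prop-2-en-1-yloxy)phenyl]propan-1-ol
Conditions: allyl bromide, K2CO3, acetone, reflux
Reagents that add atoms: allyl bromide C=CCBr
Why: Williamson etherification in which K2CO3 ionizes only the phenol (pKa about 10), so the aliphatic alcohol should stay untouched.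

Step 2
Reactants: 2 3-[3-methoxy-4-(prop-2-en-1-yloxy)phenyl]propan-1-ol
Product: 3 tert-butyl{3-[3-methoxy-4-(prop-2-en-1-yloxy)phenyl]propoxy}dimethylsilane
Conditions: TBSCl, imidazole, CH2Cl2, rt
Reagents that add atoms: tert-butyldimethylsilyl chloride CC(C)(C)[Si](C)(C)Cl
Why: Imidazole-promoted silylation of the primary alcohol gives an ether that should survive heat, base, hydride and hydrogenolysis and later distinguishes this alcohol from the one born at C3.

Step 3
Reactants: 3 tert-butyl{3-[3-methoxy-4-(prop-2-en-1-yloxy)phenyl]propoxy}dimethylsilane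
Product: 5 2-allyl-4-{3-[(tert-butyldimethylsilyl)oxy]propyl}-6-methoxyphenol, via dienone 4 (not isolated)
Conditions: N,N-diethylaniline, 200 °C, sealed tube
Reagents that add atoms: none
Why: Aromatic Claisen rearrangement ([3,3]-sigmatropic shift) can deliver the allyl group only to the single free ortho carbon, and tautomerization of dienone 4 restores the phenol.

Step 4
Reactants: 5 2-allyl-4-{3-[(tert-butyldimethylsilyl)oxy]propyl}-6-methoxyphenol; 6 [4-(benzyloxy)-3-methoxyphenyl]methanol
Product: 7 {3-[3-allyl-4-{[4-(benzyloxy)-3-methoxybenzyl]oxy}-5-methoxyphenyl]propoxy}(tert-butyl)dimethylsilane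
Conditions: PPh3, DIAD, THF, 0 °C to rt
Reagents that add atoms: none
Why: Mitsunobu etherification of a phenol with an activated benzylic alcohol should give O-alkylation only, since both ortho positions and the para position of the phenol are blocked.

Step 5
Reactants: 7 {3-[3-allyl-4-{[4-(benzyloxy)-3-methoxybenzyl]oxy}-5-methoxyphenyl]propoxy}(tert-butyl)dimethylsilane
Product: 9 2-[2-{[4-(benzyloxy)-3-methoxybenzyl]oxy}-5-{3-[(tert-butyldimethylsilyl)oxy]propyl}-3-methoxyphenyl]acetaldehyde, via diol 8 (not isolated)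
Conditions: OsO4 (2 mol%), NaIO4, 2,6-lutidine, dioxane/H2O, rt
Reagents that add atoms: sodium periodate [Na+].[O-]I(=O)(=O)=O (terminal source of the aldehyde oxygen, relayed through catalytic osmium tetroxide O=[Os](=O)(=O)=O)
Why: Lemieux–Johnson oxidation dihydroxylates the terminal alkene to diol 8 and cleaves it to the arylacetaldehyde, with 2,6-lutidine suppressing over-oxidation and the ethers and electron-rich arenes expected to be inert.

Step 6
Reactants: 9 2-[2-{[4-(benzyloxy)-3-methoxybenzyl]oxy}-5-{3-[(tert-butyldimethylsilyl)oxy]propyl}-3-methoxyphenyl]acetaldehyde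
Product: 10 2-[2-{[4-(benzyloxy)-3-methoxybenzyl]oxy}-5-{3-[(tert-butyldimethylsilyl)oxy]propyl}-3-methoxyphenyl]acetic acid
Conditions: NaClO2, NaH2PO4, 2-methyl-2-butene, t-BuOH/THF/H2O, 0 °C to rt
Reagents that add atoms: sodium chlorite [Na+].[O-]Cl=O
Why: Pinnick oxidation converts the enolizable aldehyde to the acid at buffered pH, and excess 2-methyl-2-butene traps hypochlorous acid before it can chlorinate the electron-rich rings.

Step 7
Reactants: 10 2-[2-{[4-(benzyloxy)-3-methoxybenzyl]oxy}-5-{3-[(tert-butyldimethylsilyl)oxy]propyl}-3-methoxyphenyl]acetic acid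
Product: 11 methyl 2-[2-{[4-(benzyloxy)-3-methoxybenzyl]oxy}-5-{3-[(tert-butyldimethylsilyl)oxy]propyl}-3-methoxyphenyl]acetate
Conditions: MeI, K2CO3, DMF, rt
Reagents that add atoms: iodomethane CI
Why: SN2 O-methylation of the carboxylate under mild base should give the methyl ester without touching the silyl or benzylic ethers.

Step 8
Reactants: 11 methyl 2-[2-{[4-(benzyloxy)-3-methoxybenzyl]oxy}-5-{3-[(tert-butyldimethylsilyl)oxy]propyl}-3-methoxyphenyl]acetate
Product: 12 methyl 2-[2-{[4-(benzyloxy)-3-methoxybenzyl]oxy}-5-{3-[(tert-butyldimethylsilyl)oxy]propyl}-3-methoxyphenyl]-2-diazoacetate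
Conditions: p-ABSA, DBU, MeCN, 0 °C to rt
Reagents that add atoms: 4-acetamidobenzenesulfonyl azide (p-ABSA) CC(=O)Nc1ccc(cc1)S(=O)(=O)N=[N+]=[N-]
Why: Regitz diazo transfer, in which the DBU-generated arylacetate enolate attacks the sulfonyl azide and the triazene collapses, is the standard entry to aryldiazoacetates.

Step 9
Reactants: 12 methyl 2-[2-{[4-(benzyloxy)-3-methoxybenzyl]oxy}-5-{3-[(tert-butyldimethylsilyl)oxy]propyl}-3-methoxyphenyl]-2-diazoacetate
Product: 14 methyl (2R,3S)-2-[4-(benzyloxy)-3-methoxyphenyl]-5-{3-[(tert-butyldimethylsilyl)oxy]propyl}-7-methoxy-2,3-dihydro-1-benzofuran-3-carboxylate (cis), via rhodium carbene 13 (not isolated)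
Conditions: Rh2(S-PTTL)4 (1 mol%; PTTL = N-phthaloyl-(S)-tert-leucinate), toluene, −60 °C, slow addition of 12
Reagents that add atoms: none
Why: Loss of N2 from 12 at an axial site of the dirhodium tetracarboxylate gives the electrophilic donor/acceptor carbene 13, which inserts into one of the two benzylic ether C–H bonds through a concerted, asynchronous three-centre transition state with hydride-transfer character, the positive charge developing at the future C2 being stabilized by O1 and by the para-alkoxy ring C. The closest known reaction type is the enantioselective intramolecular 1,5 C–H insertion of methyl 2-(2-benzyloxyphenyl)-2-diazoacetates under phthalimido amino acid dirhodium carboxylate catalysis, which gives cis-2-aryl-2,3-dihydrobenzofuran-3-carboxylates. Ring B closes by this 1,5-insertion through a five-membered transition-state array, forming the C2–C3 bond while the hydrogen moves from C2 to C3. C2 is set by the chiral ligand sphere, which distinguishes the two enantiotopic benzylic hydrogens, and C3 is set in the same event with the kinetic cis relationship typical of this catalyst class, but only C2 has to be right because C3 is corrected in step 10. The step needs site selectivity for the OCH2Ar hydrogens over aromatic cycloaddition, remote C–H bonds and carbene dimerization: the ortho ether places only these two hydrogens five atoms from the carbene carbon, they are the most hydridic C–H bonds in the molecule, and slow addition at low temperature keeps the diazo concentration low.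

Step 10
Reactants: 14 methyl (2R,3S)-2-[4-(benzyloxy)-3-methoxyphenyl]-5-{3-[(tert-butyldimethylsilyl)oxy]propyl}-7-methoxy-2,3-dihydro-1-benzofuran-3-carboxylate
Product: 15 methyl (2R,3R)-2-[4-(benzyloxy)-3-methoxyphenyl]-5-{3-[(tert-butyldimethylsilyl)oxy]propyl}-7-methoxy-2,3-dihydro-1-benzofuran-3-carboxylate (trans)
Conditions: NaOMe (0.3 equiv), MeOH/THF, 0 °C to rt
Reagents that add atoms: none
Why: Thermodynamic epimerization through the C3 ester enolate should place the ester trans to the C2 aryl group, while C2 has no acidic hydrogen and its ring C oxygen is capped as a benzyl ether, so no quinone methide can form and the enantiomeric purity set in step 9 is kept.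

Step 11
Reactants: 15 methyl (2R,3R)-2-[4-(benzyloxy)-3-methoxyphenyl]-5-{3-[(tert-butyldimethylsilyl)oxy]propyl}-7-methoxy-2,3-dihydro-1-benzofuran-3-carboxylate
Product: 16 [(2R,3S)-2-[4-(benzyloxy)-3-methoxyphenyl]-5-{3-[(tert-butyldimethylsilyl)oxy]propyl}-7-methoxy-2,3-dihydro-1-benzofuran-3-yl]methanol
Conditions: LiAlH4, THF, 0 °C
Reagents that add atoms: none
Why: Hydride reduction of the ester gives the primary alcohol and removes the acidity at C3, fixing the trans relationship, and the silyl and benzyl ethers are inert.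

Step 12
Reactants: 16 [(2R,3S)-2-[4-(benzyloxy)-3-methoxyphenyl]-5-{3-[(tert-butyldimethylsilyl)oxy]propyl}-7-methoxy-2,3-dihydro-1-benzofuran-3-yl]methanol
Product: 17 4-[(2R,3S)-5-{3-[(tert-butyldimethylsilyl)oxy]propyl}-3-(hydroxymethyl)-7-methoxy-2,3-dihydro-1-benzofuran-2-yl]-2-methoxyphenol
Conditions: H2 (1 atm), 10% Pd/C, EtOAc, rt
Reagents that add atoms: none
Why: Catalytic hydrogenolysis should cleave the unhindered exocyclic aryl benzyl ether faster than the ring C2–O1 bond, it is placed before any alkene enters the molecule, and the neutral solvent spares the silyl ether.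

Step 13
Reactants: 17 4-[(2R,3S)-5-{3-[(tert-butyldimethylsilyl)oxy]propyl}-3-(hydroxymethyl)-7-methoxy-2,3-dihydro-1-benzofuran-2-yl]-2-methoxyphenol; 18 (E)-3-(4-hydroxyphenyl)prop-2-enoic acid (p-coumaric acid)
Product: 19 [(2R,3S)-5-{3-[(tert-butyldimethylsilyl)oxy]propyl}-2-(4-hydroxy-3-methoxyphenyl)-7-methoxy-2,3-dihydro-1-benzofuran-3-yl]methyl (E)-3-(4-hydroxyphenyl)prop-2-enoate
Conditions: PPh3, DIAD, THF, 0 °C to rt
Reagents that add atoms: none
Why: In this Mitsunobu esterification only the aliphatic alcohol is activated as an alkoxyphosphonium ion and the carboxylic acid (pKa about 4.5) outcompetes the phenols (pKa about 10) as pronucleophile, so the unprotected phenolic acid should esterify chemoselectively at a CH2 carbon with no stereocenter touched.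

Step 14
Reactants: 19 [(2R,3S)-5-{3-[(tert-butyldimethylsilyl)oxy]propyl}-2-(4-hydroxy-3-methoxyphenyl)-7-methoxy-2,3-dihydro-1-benzofuran-3-yl]methyl (E)-3-(4-hydroxyphenyl)prop-2-enoate
Product: 20 [(2R,3S)-2-(4-hydroxy-3-methoxyphenyl)-5-(3-hydroxypropyl)-7-methoxy-2,3-dihydro-1-benzofuran-3-yl]methyl (E)-3-(4-hydroxyphenyl)prop-2-enoate
Conditions: HF·pyridine, pyridine/THF, 0 °C to rt
Reagents that add atoms: none
Why: Fluoride cleavage of the primary alkyl silyl ether under weakly acidic, non-nucleophilic conditions should spare the cinnamate ester and avoid phenoxide-driven ring opening at C2.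

Step 15
Reactants: 20 [(2R,3S)-2-(4-hydroxy-3-methoxyphenyl)-5-(3-hydroxypropyl)-7-methoxy-2,3-dihydro-1-benzofuran-3-yl]methyl (E)-3-(4-hydroxyphenyl)prop-2-enoate; 21 (E)-3-(4-hydroxy-3-methoxyphenyl)prop-2-enoic acid (ferulic acid)
Product: 22 (+)-boehmenan X
Conditions: PPh3, DIAD, THF, 0 °C to rt
Reagents that add atoms: none
Why: A second chemoselective Mitsunobu esterification, now at the unhindered primary propanol with unprotected ferulic acid, should give the target with both E alkenes and both stereocenters unchanged.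

**Compound list**

1 | 4-(3-hydroxypropyl)-2-methoxyphenol (dihydroconiferyl alcohol) | COc1cc(CCCO)ccc1O | starting material
2 | 3-[3-methoxy-4-(prop-2-en-1-yloxy)phenyl]propan-1-ol | C=CCOc1ccc(CCCO)cc1OC | intermediate
3 | tert-butyl{3-[3-methoxy-4-(prop-2-en-1-yloxy)phenyl]propoxy}dimethylsilane | C=CCOc1ccc(CCCO[Si](C)(C)C(C)(C)C)cc1OC | intermediate
4 | 6-allyl-4-{3-[(tert-butyldimethylsilyl)oxy]propyl}-2-methoxycyclohexa-2,4-dien-1-one (racemic dienone) | C=CCC1C=C(CCCO[Si](C)(C)C(C)(C)C)C=C(OC)C1=O | intermediate (not isolated)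
5 | 2-allyl-4-{3-[(tert-butyldimethylsilyl)oxy]propyl}-6-methoxyphenol | C=CCc1cc(CCCO[Si](C)(C)C(C)(C)C)cc(OC)c1O | intermediate
6 | [4-(benzyloxy)-3-methoxyphenyl]methanol (O-benzylvanillyl alcohol) | COc1cc(CO)ccc1OCc1ccccc1 | starting material
7 | {3-[3-allyl-4-{[4-(benzyloxy)-3-methoxybenzyl]oxy}-5-methoxyphenyl]propoxy}(tert-butyl)dimethylsilane | C=CCc1cc(CCCO[Si](C)(C)C(C)(C)C)cc(OC)c1OCc1ccc(OCc2ccccc2)c(OC)c1 | intermediate
8 | 3-[2-{[4-(benzyloxy)-3-methoxybenzyl]oxy}-5-{3-[(tert-butyldimethylsilyl)oxy]propyl}-3-methoxyphenyl]propane-1,2-diol (racemic) | OCC(O)Cc1cc(CCCO[Si](C)(C)C(C)(C)C)cc(OC)c1OCc1ccc(OCc2ccccc2)c(OC)c1 | intermediate (not isolated)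
9 | 2-[2-{[4-(benzyloxy)-3-methoxybenzyl]oxy}-5-{3-[(tert-butyldimethylsilyl)oxy]propyl}-3-methoxyphenyl]acetaldehyde | O=CCc1cc(CCCO[Si](C)(C)C(C)(C)C)cc(OC)c1OCc1ccc(OCc2ccccc2)c(OC)c1 | intermediate
10 | 2-[2-{[4-(benzyloxy)-3-methoxybenzyl]oxy}-5-{3-[(tert-butyldimethylsilyl)oxy]propyl}-3-methoxyphenyl]acetic acid | OC(=O)Cc1cc(CCCO[Si](C)(C)C(C)(C)C)cc(OC)c1OCc1ccc(OCc2ccccc2)c(OC)c1 | intermediate
11 | methyl 2-[2-{[4-(benzyloxy)-3-methoxybenzyl]oxy}-5-{3-[(tert-butyldimethylsilyl)oxy]propyl}-3-methoxyphenyl]acetate | COC(=O)Cc1cc(CCCO[Si](C)(C)C(C)(C)C)cc(OC)c1OCc1ccc(OCc2ccccc2)c(OC)c1 | intermediate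
12 | methyl 2-[2-{[4-(benzyloxy)-3-methoxybenzyl]oxy}-5-{3-[(tert-butyldimethylsilyl)oxy]propyl}-3-methoxyphenyl]-2-diazoacetate | COC(=O)C(=[N+]=[N-])c1cc(CCCO[Si](C)(C)C(C)(C)C)cc(OC)c1OCc1ccc(OCc2ccccc2)c(OC)c1 | intermediate
13 | dirhodium carbene of 12 on Rh2(S-PTTL)4 (carboxylate ligands written as ions) | COC(=O)C(=[Rh+2])c1cc(CCCO[Si](C)(C)C(C)(C)C)cc(OC)c1OCc1ccc(OCc2ccccc2)c(OC)c1.[Rh+2].CC(C)(C)[C@H](N1C(=O)c2ccccc2C1=O)C([O-])=O.CC(C)(C)[C@H](N1C(=O)c2ccccc2C1=O)C([O-])=O.CC(C)(C)[C@H](N1C(=O)c2ccccc2C1=O)C([O-])=O.CC(C)(C)[C@H](N1C(=O)c2ccccc2C1=O)C([O-])=O | intermediate (not isolated)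
14 | methyl (2R,3S)-2-[4-(benzyloxy)-3-methoxyphenyl]-5-{3-[(tert-butyldimethylsilyl)oxy]propyl}-7-methoxy-2,3-dihydro-1-benzofuran-3-carboxylate (cis) | CC(C)(C)[Si](C)(C)OCCCc1cc(OC)c2c(c1)[C@H](C(=O)OC)[C@H](c1ccc(OCc3ccccc3)c(OC)c1)O2 | intermediate
15 | methyl (2R,3R)-2-[4-(benzyloxy)-3-methoxyphenyl]-5-{3-[(tert-butyldimethylsilyl)oxy]propyl}-7-methoxy-2,3-dihydro-1-benzofuran-3-carboxylate (trans) | CC(C)(C)[Si](C)(C)OCCCc1cc(OC)c2c(c1)[C@@H](C(=O)OC)[C@H](c1ccc(OCc3ccccc3)c(OC)c1)O2 | intermediate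
16 | [(2R,3S)-2-[4-(benzyloxy)-3-methoxyphenyl]-5-{3-[(tert-butyldimethylsilyl)oxy]propyl}-7-methoxy-2,3-dihydro-1-benzofuran-3-yl]methanol | CC(C)(C)[Si](C)(C)OCCCc1cc(OC)c2c(c1)[C@@H](CO)[C@H](c1ccc(OCc3ccccc3)c(OC)c1)O2 | intermediate
17 | 4-[(2R,3S)-5-{3-[(tert-butyldimethylsilyl)oxy]propyl}-3-(hydroxymethyl)-7-methoxy-2,3-dihydro-1-benzofuran-2-yl]-2-methoxyphenol | CC(C)(C)[Si](C)(C)OCCCc1cc(OC)c2c(c1)[C@@H](CO)[C@H](c1ccc(O)c(OC)c1)O2 | intermediate
18 | (E)-3-(4-hydroxyphenyl)prop-2-enoic acid (p-coumaric acid) | OC(=O)/C=C/c1ccc(O)cc1 | starting material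
19 | [(2R,3S)-5-{3-[(tert-butyldimethylsilyl)oxy]propyl}-2-(4-hydroxy-3-methoxyphenyl)-7-methoxy-2,3-dihydro-1-benzofuran-3-yl]methyl (E)-3-(4-hydroxyphenyl)prop-2-enoate | CC(C)(C)[Si](C)(C)OCCCc1cc(OC)c2c(c1)[C@@H](COC(=O)/C=C/c1ccc(O)cc1)[C@H](c1ccc(O)c(OC)c1)O2 | intermediate
20 | [(2R,3S)-2-(4-hydroxy-3-methoxyphenyl)-5-(3-hydroxypropyl)-7-methoxy-2,3-dihydro-1-benzofuran-3-yl]methyl (E)-3-(4-hydroxyphenyl)prop-2-enoate | OCCCc1cc(OC)c2c(c1)[C@@H](COC(=O)/C=C/c1ccc(O)cc1)[C@H](c1ccc(O)c(OC)c1)O2 | intermediate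
21 | (E)-3-(4-hydroxy-3-methoxyphenyl)prop-2-enoic acid (ferulic acid) | COc1cc(/C=C/C(=O)O)ccc1O | starting material
22 | (+)-boehmenan X | COc1cc(/C=C/C(=O)OCCCc2cc(OC)c3c(c2)[C@@H](COC(=O)/C=C/c2ccc(O)cc2)[C@H](c2ccc(O)c(OC)c2)O3)ccc1O | target

**Step count**

Total: 15 steps. Longest linear sequence: 15 steps (1 to 22); compounds 6, 18 and 21 are purchased.

**Steps most likely to fail, with fallbacks**

Step 9. The carbene may dimerize, or the catalyst may lose enantiofacial control with this heavily oxygenated, Lewis-basic substrate. The fallback moves stereocontrol from the catalyst to a covalently bound auxiliary and sets out from acid 10. Aminolysis of methyl (R)-lactate with pyrrolidine should give (R)-2-hydroxy-1-(pyrrolidin-1-yl)propan-1-one F1. Esterification of 10 with it (EDC·HCl, DMAP, CH2Cl2) should give the lactamide ester F2, and diazo transfer (p-ABSA, DBU, MeCN) the diazo ester F3. Insertion with Rh2(DOSP)4 (the enantiomer matched to the auxiliary; DOSP = N-(4-dodecylphenylsulfonyl)prolinate) in CH2Cl2 is expected to give the trans-(2R,3R) auxiliary ester F4 directly, this ester and catalyst combination being the known trans-selective variant of the same C–H insertion. The (R)-lactamide is taken as the one matched to the (2R,3R) series; the antipodal lactamide would be used otherwise. LiBH4 (THF, 0 °C to rt) then removes the auxiliary reductively and the route is rejoined at alcohol 16.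

Step 10. The C3 enolate may expel the ring phenoxide (ring opening by β-elimination), which would erode yield and enantiomeric purity, or the equilibration may stop short. The fallback moves the epimerization to the aldehyde oxidation level, where a weak amine base suffices, and sets out from cis ester 14. DIBAL-H (toluene, −78 °C) should give the cis aldehyde F5, catalytic DBU (CH2Cl2, 0 °C) should equilibrate it to the trans aldehyde F6, and NaBH4 (MeOH, 0 °C) returns the route at alcohol 16.

Step 13. The activated, β-branched alkoxyphosphonium ion may undergo elimination, or chemoselectivity may be lost through O-alkylation of a phenol. The fallback replaces selective activation of the alcohol by exhaustive acylation followed by selective unmasking, and sets out from 17. Acylation of both the alcohol and the ring C phenol with commercial (E)-4-acetoxycinnamic acid (EDC·HCl, DMAP, CH2Cl2) should give the bis(4-acetoxycinnamoyl) compound F7. Pyrrolidine (CH2Cl2, 0 °C) is expected to cleave the three aryl esters by aminolysis while leaving the alkyl cinnamate, which rejoins the route at 19.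

**Further compounds**

F1 | step 9 | (R)-2-hydroxy-1-(pyrrolidin-1-yl)propan-1-one | C[C@@H](O)C(=O)N1CCCC1
F2 | step 9 | (R)-1-oxo-1-(pyrrolidin-1-yl)propan-2-yl 2-[2-{[4-(benzyloxy)-3-methoxybenzyl]oxy}-5-{3-[(tert-butyldimethylsilyl)oxy]propyl}-3-methoxyphenyl]acetate | C[C@@H](OC(=O)Cc1cc(CCCO[Si](C)(C)C(C)(C)C)cc(OC)c1OCc1ccc(OCc2ccccc2)c(OC)c1)C(=O)N1CCCC1
F3 | step 9 | (R)-1-oxo-1-(pyrrolidin-1-yl)propan-2-yl 2-[2-{[4-(benzyloxy)-3-methoxybenzyl]oxy}-5-{3-[(tert-butyldimethylsilyl)oxy]propyl}-3-methoxyphenyl]-2-diazoacetate | C[C@@H](OC(=O)C(=[N+]=[N-])c1cc(CCCO[Si](C)(C)C(C)(C)C)cc(OC)c1OCc1ccc(OCc2ccccc2)c(OC)c1)C(=O)N1CCCC1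
F4 | step 9 | (R)-1-oxo-1-(pyrrolidin-1-yl)propan-2-yl (2R,3R)-2-[4-(benzyloxy)-3-methoxyphenyl]-5-{3-[(tert-butyldimethylsilyl)oxy]propyl}-7-methoxy-2,3-dihydro-1-benzofuran-3-carboxylate | CC(C)(C)[Si](C)(C)OCCCc1cc(OC)c2c(c1)[C@@H](C(=O)O[C@H](C)C(=O)N1CCCC1)[C@H](c1ccc(OCc3ccccc3)c(OC)c1)O2
F5 | step 10 | (2R,3S)-2-[4-(benzyloxy)-3-methoxyphenyl]-5-{3-[(tert-butyldimethylsilyl)oxy]propyl}-7-methoxy-2,3-dihydro-1-benzofuran-3-carbaldehyde (cis) | CC(C)(C)[Si](C)(C)OCCCc1cc(OC)c2c(c1)[C@H](C=O)[C@H](c1ccc(OCc3ccccc3)c(OC)c1)O2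
F6 | step 10 | (2R,3R)-2-[4-(benzyloxy)-3-methoxyphenyl]-5-{3-[(tert-butyldimethylsilyl)oxy]propyl}-7-methoxy-2,3-dihydro-1-benzofuran-3-carbaldehyde (trans) | CC(C)(C)[Si](C)(C)OCCCc1cc(OC)c2c(c1)[C@@H](C=O)[C@H](c1ccc(OCc3ccccc3)c(OC)c1)O2
F7 | step 13 | [(2R,3S)-2-(4-{[(E)-3-(4-acetoxyphenyl)prop-2-enoyl]oxy}-3-methoxyphenyl)-5-{3-[(tert-butyldimethylsilyl)oxy]propyl}-7-methoxy-2,3-dihydro-1-benzofuran-3-yl]methyl (E)-3-(4-acetoxyphenyl)prop-2-enoate | CC(C)(C)[Si](C)(C)OCCCc1cc(OC)c2c(c1)[C@@H](COC(=O)/C=C/c1ccc(OC(C)=O)cc1)[C@H](c1ccc(OC(=O)/C=C/c3ccc(OC(C)=O)cc3)c(OC)c1)O2
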